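## Retrosynthetic overview

1. The chain ketone is cut between C=O and the allylic CH2: a (Z)-allyl sulfone carbanion (fragment B) acylated by a δ-lactone, then desulfonylation. The enone is cut at the carbinol–vinyl bond: an (E)-vinyllithium (fragment C) plus a neopentyl aldehyde, then oxidation.
2. The CHO / CH2CO2Me pair on the cyclopentane (fragment A) comes from ozonolysis of a silyl enol ether of meso cis-1,5-dimethylbicyclo[3.3.0]octan-3-one. One enantioselective deprotonation fixes the absolute configuration of both quaternary centres.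
3. The meso ketone comes from cis-1,5-dimethylbicyclo[3.3.0]octane-3,7-dione by mono-ketalisation and Wolff–Kishner reduction.
4. Rings are formed only in step 1 (Weiss–Cook condensation of biacetyl with two dimethyl 3-oxoglutarate). The first cyclopentane closes by intramolecular aldol addition, the second by intramolecular Michael addition, which sets the two methyl-bearing quaternary carbons cis. One ring survives as the cyclopentane of the target; the other is cleaved in step 7.
5. Fragment B: 2-allyl-6-methylphenol → silylated hydroquinone → arylacetaldehyde → Still–Gennari (Z)-enoate → allyl sulfone. Fragment C: 2-methylbut-3-yn-2-ol → (E)-vinylstannane.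

The route is written for the enantiomer of lithium bis(1-phenylethyl)amide that removes the proton leading to (1S,5R)-13 (the sense is not predicted from a model).

## Route

Step 1
Reactants: 1 butane-2,3-dione (biacetyl); 2 dimethyl 3-oxopentanedioate (2 equiv)
Product: 6 tetramethyl cis-1,5-dimethyl-3,7-dioxobicyclo[3.3.0]octane-2,4,6,8-tetracarboxylate (isolated as its bis-enol tautomer), via acyclic aldol adduct 3 (not isolated), via hydroxycyclopentenone 4 (not isolated), via cyclopentenone Michael precursor 5 (not isolated)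
Conditions: aq NaHCO3 (pH 8.3), rt, 24 h; filter
Reagents that add atoms: none
Why: Weiss–Cook condensation: aldol adduct 3 closes the first cyclopentane by intramolecular aldol addition and dehydrates to 4, a second oxoglutarate adds in a Michael reaction and, after dehydration to 5, the second ring closes by intramolecular Michael addition, which can only give the cis-fused bicycle and so places the two quaternary methyl groups cis (meso, no absolute configuration yet).

Step 2
Reactants: 6 tetraester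
Product: 7 cis-1,5-dimethylbicyclo[3.3.0]octane-3,7-dione
Conditions: 1 M HCl, AcOH, reflux
Reagents that add atoms: none
Why: Acid hydrolysis of the four β-keto esters followed by fourfold decarboxylation; the ring-fusion carbons are quaternary and cannot epimerise.

Step 3
Reactants: 7 cis-1,5-dimethylbicyclo[3.3.0]octane-3,7-dione
Product: 8 cis-1,5-dimethylbicyclo[3.3.0]octane-3,7-dione mono(2,2-dimethylpropane-1,3-diyl) ketal
Conditions: 2,2-dimethylpropane-1,3-diol (1.0 equiv), p-toluenesulfonic acid (cat.), PhH, reflux, Dean–Stark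
Reagents that add atoms: 2,2-dimethylpropane-1,3-diol, OCC(C)(C)CO
Why: Acid-catalysed ketalisation with one equivalent of diol differentiates the two equivalent ketones (statistical; bis-ketal and recovered 7 are recycled).

Step 4
Reactants: 8 mono-ketal
Product: 10 cis-1,5-dimethylbicyclo[3.3.0]octan-3-one 2,2-dimethylpropane-1,3-diyl ketal, via hydrazone 9 (not isolated)
Conditions: N2H4·H2O, KOH, diethylene glycol, 130 °C then 200 °C
Reagents that add atoms: none
Why: Wolff–Kishner reduction (Huang-Minlon procedure) removes the free ketone through its hydrazone, and the ketal is stable to the hot base.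

Step 5
Reactants: 10 ketal
Product: 11 cis-1,5-dimethylbicyclo[3.3.0]octan-3-one (meso)
Conditions: 2 M HCl, THF, rt
Reagents that add atoms: water, O
Why: Acid-catalysed ketal hydrolysis frees the meso ketone whose two α-methylene groups are enantiotopic.

Step 6
Reactants: 11 meso ketone
Product: 13 (1S,5R)-1,5-dimethyl-3-(trimethylsilyloxy)bicyclo[3.3.0]oct-2-ene, via lithium enolate 12 (not isolated)
Conditions: C2-symmetric bis(1-phenylethyl)amine (the enantiomer that delivers (1S,5R)-13), n-BuLi (n-C4H9Li), LiCl, THF, −78 °C; Me3SiCl then 11, −100 °C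
Reagents that add atoms: chlorotrimethylsilane, C[Si](C)(C)Cl
Why: Enantioselective deprotonation of a meso ketone by a chiral lithium amide with internal silyl quench selects one of the enantiotopic α-methylene groups and thereby fixes the absolute configuration at both existing quaternary carbons (about 85–90% ee expected by analogy with other bicyclo[3.3.0]octan-3-ones).

Step 7
Reactants: 13 silyl enol ether
Product: 15 2-[(1R,2R)-2-formyl-1,2-dimethylcyclopentyl]acetic acid, via methoxy hydroperoxide silyl ester 14 (not isolated)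
Conditions: O3, CH2Cl2/MeOH, −78 °C; Me2S, −78 °C → rt; aqueous work-up
Reagents that add atoms: ozone, [O-][O+]=O
Why: Ozonolysis of the silyl enol ether with reductive work-up cleaves the C2=C3 bond to leave CHO on one quaternary carbon and CH2CO2H on the other without touching either stereocentre.

Step 8
Reactants: 15 aldehyde acid
Product: 16 methyl 2-[(1R,2R)-2-formyl-1,2-dimethylcyclopentyl]acetate
Conditions: Me3SiCHN2, MeOH/PhMe, 0 °C
Reagents that add atoms: (trimethylsilyl)diazomethane, C[Si](C)(C)C=[N+]=[N-]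
Why: Diazoalkane O-methylation of the carboxylic acid is non-basic and leaves the aldehyde, which has no α-hydrogen, untouched.

Step 9
Reactants: 17 2-methylbut-3-yn-2-ol
Product: 18 triethyl[(2-methylbut-3-yn-2-yl)oxy]silane
Conditions: Et3SiOTf, 2,6-lutidine, CH2Cl2, 0 °C
Reagents that add atoms: triethylsilyl trifluoromethanesulfonate, CC[Si](CC)(CC)OS(=O)(=O)C(F)(F)F
Why: Silylation of the hindered tertiary alcohol with the reactive silyl triflate.

Step 10
Reactants: 18 silyl ether
Product: 19 tributyl[(E)-3-methyl-3-(triethylsilyloxy)but-1-en-1-yl]stannane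
Conditions: Bu3SnH, PdCl2(PPh3)2 (2 mol %), THF, rt
Reagents that add atoms: tributylstannane, CCCC[SnH](CCCC)CCCC
Why: Palladium-catalysed syn-hydrostannylation of the terminal alkyne, in which the fully substituted propargylic carbon steers tin to the terminal carbon and gives the (E)-vinylstannane.

Step 11
Reactants: 16 aldehyde ester; 19 vinylstannane
Product: 22 (4aR,7aR)-4a,7a-dimethyl-1-[(E)-3-methyl-3-(triethylsilyloxy)but-1-en-1-yl]hexahydrocyclopenta[c]pyran-3(1H)-one (cis-fused δ-lactone, mixture of epimers at C1), via vinyllithium 20 (not isolated), via lithium alkoxide 21 (not isolated)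
Conditions: 19 (1.1 equiv), n-BuLi (1.05 equiv), THF, −78 °C; 16, −78 °C → rt; aq NH4Cl
Reagents that add atoms: none
Why: Tin–lithium exchange with retention of the E geometry, 1,2-addition of the vinyllithium to the aldehyde (far more electrophilic than the ester at −78 °C), then lactonisation of the cis-placed alkoxide onto the methyl ester on warming; the new carbinol centre forms as an epimer mixture that is removed by the oxidation in step 22.

Step 12
Reactants: 23 2-allyl-6-methylphenol
Product: 24 2-methyl-6-(prop-2-en-1-yl)cyclohexa-2,5-diene-1,4-dione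
Conditions: K2NO(SO3)2 (Fremy's salt, 2.2 equiv), KH2PO4, H2O/acetone, 0 °C → rt
Reagents that add atoms: potassium nitrosodisulfonate, [K+].[K+].[O]N(S(=O)(=O)[O-])S(=O)(=O)[O-]
Why: Teuber oxidation of a 2,6-disubstituted phenol with a free para position gives the p-quinone, which places the second oxygen regiospecifically.

Step 13
Reactants: 24 quinone
Product: 25 2-methyl-6-(prop-2-en-1-yl)benzene-1,4-diol
Conditions: Na2S2O4, H2O/Et2O, rt, N2
Reagents that add atoms: none
Why: Dithionite reduction of the quinone to the hydroquinone.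

Step 14
Reactants: 25 hydroquinone
Product: 26 1,4-bis(tert-butyldimethylsilyloxy)-2-methyl-6-(prop-2-en-1-yl)benzene
Conditions: t-BuMe2SiCl (2.5 equiv), imidazole, DMF, 40 °C
Reagents that add atoms: tert-butyldimethylsilyl chloride, CC(C)(C)[Si](C)(C)Cl
Why: Silyl protection of both phenols blocks air oxidation and allows a final fluoride deprotection that needs neither strong acid nor base.

Step 15
Reactants: 26 bis-silyl ether
Product: 28 2-[2,5-bis(tert-butyldimethylsilyloxy)-3-methylphenyl]acetaldehyde, via ozonide 27 (not isolated)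
Conditions: O3 (1 equiv, Sudan red 7B end point), CH2Cl2, −78 °C; PPh3, → rt; used crude
Reagents that add atoms: ozone, [O-][O+]=O
Why: Ozonolysis of the terminal alkene with reductive work-up, the monosubstituted alkene reacting faster than the silylated arene when ozone is limited to one equivalent.

Step 16
Reactants: 28 arylacetaldehyde; 29 ethyl 2-[bis(2,2,2-trifluoroethoxy)phosphoryl]propanoate
Product: 31 ethyl (Z)-4-[2,5-bis(tert-butyldimethylsilyloxy)-3-methylphenyl]-2-methylbut-2-enoate, via potassium phosphonate carbanion 30 (not isolated)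
Conditions: KN(SiMe3)2, 18-crown-6, THF, −78 °C
Reagents that add atoms: none
Why: Still–Gennari variant of the Horner–Wadsworth–Emmons olefination: the electron-poor phosphonate eliminates fast from the kinetic adduct and gives the trisubstituted (Z)-enoate, with the ester cis to the ArCH2 group.

Step 17
Reactants: 31 (Z)-enoate
Product: 32 (Z)-4-[2,5-bis(tert-butyldimethylsilyloxy)-3-methylphenyl]-2-methylbut-2-en-1-ol
Conditions: i-Bu2AlH (2.3 equiv), CH2Cl2, −78 °C; aq KNaC4H4O6 (potassium sodium tartrate)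
Reagents that add atoms: none
Why: 1,2-Reduction of the enoate by the aluminium hydride gives the allylic alcohol with the olefin geometry unchanged.

Step 18
Reactants: 32 (Z)-allylic alcohol
Product: 33 1-[(Z)-4-bromo-3-methylbut-2-en-1-yl]-2,5-bis(tert-butyldimethylsilyloxy)-3-methylbenzene
Conditions: CBr4, PPh3, CH2Cl2, 0 °C
Reagents that add atoms: carbon tetrabromide, BrC(Br)(Br)Br
Why: Appel bromination substitutes the primary allylic alcohol by SN2 under neutral conditions, without allylic transposition or loss of Z geometry.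

Step 19
Reactants: 33 (Z)-allylic bromide
Product: 34 2,5-bis(tert-butyldimethylsilyloxy)-3-methyl-1-[(Z)-3-methyl-4-(phenylsulfonyl)but-2-en-1-yl]benzene
Conditions: PhSO2Na, DMF, rt
Reagents that add atoms: sodium benzenesulfinate, [Na+].[O-]S(=O)c1ccccc1
Why: SN2 S-alkylation of the sulfinate at the primary allylic carbon.

Step 20
Reactants: 22 lactone; 34 allyl sulfone
Product: 36 (4Z)-6-[2,5-bis(tert-butyldimethylsilyloxy)-3-methylphenyl]-1-[(1R,2R)-2-[(E)-1-hydroxy-4-methyl-4-(triethylsilyloxy)pent-2-en-1-yl]-1,2-dimethylcyclopentyl]-4-methyl-3-(phenylsulfonyl)hex-4-en-2-one (mixture of diastereomers at C3 and the carbinol carbon), via lithiated sulfone 35 (not isolated)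
Conditions: 34 (2.2 equiv), n-BuLi (2.1 equiv), THF, −78 °C; 22, −78 → −30 °C; aq NH4Cl (excess 34 recovered)
Reagents that add atoms: none
Why: Acylation of an α-sulfonyl allyl carbanion, which reacts at its α-carbon with the lactone carbonyl; the β-keto sulfone formed is deprotonated by the second equivalent of 35, which stops over-addition, and the olefin geometry is held at low temperature.

Step 21
Reactants: 36 β-keto sulfone
Product: 37 (4Z)-6-[2,5-bis(tert-butyldimethylsilyloxy)-3-methylphenyl]-1-[(1R,2R)-2-[(E)-1-hydroxy-4-methyl-4-(triethylsilyloxy)pent-2-en-1-yl]-1,2-dimethylcyclopentyl]-4-methylhex-4-en-2-one (mixture of carbinol epimers)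
Conditions: SmI2 (3 equiv), THF/MeOH, −78 °C
Reagents that add atoms: none
Why: Reductive desulfonylation of the β-keto sulfone by single-electron transfer; the samarium dienolate is protonated at the α-carbon, which gives the β,γ-unsaturated ketone with the (Z)-alkene intact.

Step 22
Reactants: 37 hydroxy ketone
Product: 38 (E)-1-[(1R,2R)-2-[(Z)-6-[2,5-bis(tert-butyldimethylsilyloxy)-3-methylphenyl]-4-methyl-2-oxohex-4-en-1-yl]-1,2-dimethylcyclopentyl]-4-methyl-4-(triethylsilyloxy)pent-2-en-1-one
Conditions: Dess–Martin periodinane, pyridine, CH2Cl2, 0 °C → rt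
Reagents that add atoms: none
Why: Dess–Martin oxidation of the only free (secondary allylic) alcohol gives the (E)-enone under buffered conditions that do not move the β,γ-double bond into conjugation.

Step 23
Reactants: 38 fully silylated precursor
Product: 39 (E)-1-[(1R,2R)-2-[(Z)-6-(2,5-dihydroxy-3-methylphenyl)-4-methyl-2-oxohex-4-en-1-yl]-1,2-dimethylcyclopentyl]-4-hydroxy-4-methylpent-2-en-1-one (target)
Conditions: HF·pyridine, pyridine, THF, 0 °C → rt, Ar; degassed work-up
Reagents that add atoms: none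
Why: Fluoride-mediated desilylation removes the two aryl silyl ethers and the tertiary silyl ether in one step; the buffered medium avoids chroman formation and enone migration, and argon keeps the hydroquinone from air oxidation.

## Compound list

1 | butane-2,3-dione | CC(=O)C(C)=O | starting material
2 | dimethyl 3-oxopentanedioate | COC(=O)CC(=O)CC(=O)OC | starting material
3 | dimethyl 2-(2-hydroxy-3-oxobutan-2-yl)-3-oxopentanedioate (not isolated, diastereomer mixture) | COC(=O)CC(=O)C(C(=O)OC)C(C)(O)C(C)=O | intermediate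
4 | dimethyl 3-hydroxy-2,3-dimethyl-5-oxocyclopent-1-ene-1,4-dicarboxylate (not isolated, racemic mixture) | COC(=O)C1=C(C)C(C)(O)C(C(=O)OC)C1=O | intermediate
5 | dimethyl 2-[3,5-bis(methoxycarbonyl)-1,2-dimethyl-4-oxocyclopent-2-en-1-yl]-3-oxopentanedioate (not isolated) | COC(=O)CC(=O)C(C(=O)OC)C1(C)C(C)=C(C(=O)OC)C(=O)C1C(=O)OC | intermediate
6 | tetramethyl cis-1,5-dimethyl-3,7-dioxobicyclo[3.3.0]octane-2,4,6,8-tetracarboxylate (keto form drawn; ester-bearing carbons enolised) | O=C1C(C(=O)OC)[C@]2(C)C(C(=O)OC)C(=O)C(C(=O)OC)[C@]2(C)C1C(=O)OC | intermediate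
7 | cis-1,5-dimethylbicyclo[3.3.0]octane-3,7-dione (achiral) | O=C1C[C@]2(C)CC(=O)C[C@]2(C)C1 | intermediate
8 | cis-1,5-dimethylbicyclo[3.3.0]octane-3,7-dione mono(2,2-dimethylpropane-1,3-diyl) ketal (achiral) | O=C1C[C@]2(C)CC3(OCC(C)(C)CO3)C[C@]2(C)C1 | intermediate
9 | hydrazone of 8 (not isolated) | NN=C1C[C@]2(C)CC3(OCC(C)(C)CO3)C[C@]2(C)C1 | intermediate
10 | cis-1,5-dimethylbicyclo[3.3.0]octan-3-one 2,2-dimethylpropane-1,3-diyl ketal | C1C[C@]2(C)CC3(OCC(C)(C)CO3)C[C@]2(C)C1 | intermediate
11 | cis-1,5-dimethylbicyclo[3.3.0]octan-3-one (meso) | O=C1C[C@]2(C)CCC[C@]2(C)C1 | intermediate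
12 | lithium (1S,5R)-1,5-dimethylbicyclo[3.3.0]oct-2-en-3-olate (not isolated) | [Li+].[O-]C1=C[C@]2(C)CCC[C@]2(C)C1 | intermediate
13 | (1S,5R)-1,5-dimethyl-3-(trimethylsilyloxy)bicyclo[3.3.0]oct-2-ene | C[Si](C)(C)OC1=C[C@]2(C)CCC[C@]2(C)C1 | intermediate
14 | trimethylsilyl 2-[(1R,2R)-2-[hydroperoxy(methoxy)methyl]-1,2-dimethylcyclopentyl]acetate (not isolated, acetal carbon undefined) | C[Si](C)(C)OC(=O)C[C@@]1(C)CCC[C@@]1(C)C(OC)OO | intermediate
15 | 2-[(1R,2R)-2-formyl-1,2-dimethylcyclopentyl]acetic acid | OC(=O)C[C@@]1(C)CCC[C@@]1(C)C=O | intermediate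
16 | methyl 2-[(1R,2R)-2-formyl-1,2-dimethylcyclopentyl]acetate | COC(=O)C[C@@]1(C)CCC[C@@]1(C)C=O | intermediate
17 | 2-methylbut-3-yn-2-ol | CC(C)(O)C#C | starting material
18 | triethyl[(2-methylbut-3-yn-2-yl)oxy]silane | CC[Si](CC)(CC)OC(C)(C)C#C | intermediate
19 | tributyl[(E)-3-methyl-3-(triethylsilyloxy)but-1-en-1-yl]stannane | CCCC[Sn](CCCC)(CCCC)/C=C/C(C)(C)O[Si](CC)(CC)CC | intermediate
20 | [(E)-3-methyl-3-(triethylsilyloxy)but-1-en-1-yl]lithium (not isolated) | [Li]/C=C/C(C)(C)O[Si](CC)(CC)CC | intermediate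
21 | lithium alkoxide of methyl 2-[(1R,2R)-2-[(E)-1-hydroxy-4-methyl-4-(triethylsilyloxy)pent-2-en-1-yl]-1,2-dimethylcyclopentyl]acetate (not isolated, carbinol epimers) | COC(=O)C[C@@]1(C)CCC[C@@]1(C)C([O-])/C=C/C(C)(C)O[Si](CC)(CC)CC.[Li+] | intermediate
22 | (4aR,7aR)-4a,7a-dimethyl-1-[(E)-3-methyl-3-(triethylsilyloxy)but-1-en-1-yl]hexahydrocyclopenta[c]pyran-3(1H)-one (C1 epimers) | O=C1C[C@@]2(C)CCC[C@@]2(C)C(/C=C/C(C)(C)O[Si](CC)(CC)CC)O1 | intermediate
23 | 2-allyl-6-methylphenol | C=CCc1cccc(C)c1O | starting material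
24 | 2-methyl-6-(prop-2-en-1-yl)cyclohexa-2,5-diene-1,4-dione | C=CCC1=CC(=O)C=C(C)C1=O | intermediate
25 | 2-methyl-6-(prop-2-en-1-yl)benzene-1,4-diol | C=CCc1cc(O)cc(C)c1O | intermediate
26 | 1,4-bis(tert-butyldimethylsilyloxy)-2-methyl-6-(prop-2-en-1-yl)benzene | C=CCc1cc(O[Si](C)(C)C(C)(C)C)cc(C)c1O[Si](C)(C)C(C)(C)C | intermediate
27 | 3-[2,5-bis(tert-butyldimethylsilyloxy)-3-methylbenzyl]-1,2,4-trioxolane (not isolated) | C1(Cc2cc(O[Si](C)(C)C(C)(C)C)cc(C)c2O[Si](C)(C)C(C)(C)C)OCOO1 | intermediate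
28 | 2-[2,5-bis(tert-butyldimethylsilyloxy)-3-methylphenyl]acetaldehyde | O=CCc1cc(O[Si](C)(C)C(C)(C)C)cc(C)c1O[Si](C)(C)C(C)(C)C | intermediate
29 | ethyl 2-[bis(2,2,2-trifluoroethoxy)phosphoryl]propanoate | CCOC(=O)C(C)P(=O)(OCC(F)(F)F)OCC(F)(F)F | starting material
30 | potassium salt of the carbanion of 29 (not isolated) | CCOC(=O)[C-](C)P(=O)(OCC(F)(F)F)OCC(F)(F)F.[K+] | intermediate
31 | ethyl (Z)-4-[2,5-bis(tert-butyldimethylsilyloxy)-3-methylphenyl]-2-methylbut-2-enoate | C/C(=C/Cc1cc(O[Si](C)(C)C(C)(C)C)cc(C)c1O[Si](C)(C)C(C)(C)C)C(=O)OCC | intermediate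
32 | (Z)-4-[2,5-bis(tert-butyldimethylsilyloxy)-3-methylphenyl]-2-methylbut-2-en-1-ol | C/C(=C/Cc1cc(O[Si](C)(C)C(C)(C)C)cc(C)c1O[Si](C)(C)C(C)(C)C)CO | intermediate
33 | 1-[(Z)-4-bromo-3-methylbut-2-en-1-yl]-2,5-bis(tert-butyldimethylsilyloxy)-3-methylbenzene | C/C(=C/Cc1cc(O[Si](C)(C)C(C)(C)C)cc(C)c1O[Si](C)(C)C(C)(C)C)CBr | intermediate
34 | 2,5-bis(tert-butyldimethylsilyloxy)-3-methyl-1-[(Z)-3-methyl-4-(phenylsulfonyl)but-2-en-1-yl]benzene | C/C(=C/Cc1cc(O[Si](C)(C)C(C)(C)C)cc(C)c1O[Si](C)(C)C(C)(C)C)CS(=O)(=O)c1ccccc1 | intermediate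
35 | α-lithio derivative of 34 (not isolated) | C/C(=C/Cc1cc(O[Si](C)(C)C(C)(C)C)cc(C)c1O[Si](C)(C)C(C)(C)C)[CH-]S(=O)(=O)c1ccccc1.[Li+] | intermediate
36 | (4Z)-6-[2,5-bis(tert-butyldimethylsilyloxy)-3-methylphenyl]-1-[(1R,2R)-2-[(E)-1-hydroxy-4-methyl-4-(triethylsilyloxy)pent-2-en-1-yl]-1,2-dimethylcyclopentyl]-4-methyl-3-(phenylsulfonyl)hex-4-en-2-one (diastereomer mixture) | C/C(=C/Cc1cc(O[Si](C)(C)C(C)(C)C)cc(C)c1O[Si](C)(C)C(C)(C)C)C(C(=O)C[C@@]1(C)CCC[C@@]1(C)C(O)/C=C/C(C)(C)O[Si](CC)(CC)CC)S(=O)(=O)c1ccccc1 | intermediate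
37 | (4Z)-6-[2,5-bis(tert-butyldimethylsilyloxy)-3-methylphenyl]-1-[(1R,2R)-2-[(E)-1-hydroxy-4-methyl-4-(triethylsilyloxy)pent-2-en-1-yl]-1,2-dimethylcyclopentyl]-4-methylhex-4-en-2-one (carbinol epimers) | C/C(=C/Cc1cc(O[Si](C)(C)C(C)(C)C)cc(C)c1O[Si](C)(C)C(C)(C)C)CC(=O)C[C@@]1(C)CCC[C@@]1(C)C(O)/C=C/C(C)(C)O[Si](CC)(CC)CC | intermediate
38 | (E)-1-[(1R,2R)-2-[(Z)-6-[2,5-bis(tert-butyldimethylsilyloxy)-3-methylphenyl]-4-methyl-2-oxohex-4-en-1-yl]-1,2-dimethylcyclopentyl]-4-methyl-4-(triethylsilyloxy)pent-2-en-1-one | C/C(=C/Cc1cc(O[Si](C)(C)C(C)(C)C)cc(C)c1O[Si](C)(C)C(C)(C)C)CC(=O)C[C@@]1(C)CCC[C@@]1(C)C(=O)/C=C/C(C)(C)O[Si](CC)(CC)CC | intermediate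
39 | (E)-1-[(1R,2R)-2-[(Z)-6-(2,5-dihydroxy-3-methylphenyl)-4-methyl-2-oxohex-4-en-1-yl]-1,2-dimethylcyclopentyl]-4-hydroxy-4-methylpent-2-en-1-one | C/C(=C/Cc1cc(O)cc(C)c1O)CC(=O)C[C@@]1(C)CCC[C@@]1(C)C(=O)/C=C/C(C)(C)O | target

## Step count and risks

Total step count: 23 (fragment A: steps 1–8; fragment C: steps 9–10; fragment B: steps 12–19; union and end game: steps 11, 20–23).
Longest linear sequence: 13 steps (1–8, 11, 20–23). The branch from 23 is 12 steps and the branch from 17 is 7 steps.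

Three steps most likely to fail:

Step 6 (enantioselective deprotonation: ee may be insufficient). Fallback by resolution instead of asymmetric deprotonation: setting out from 11, LiN(iPr)2 and Me3SiCl in THF at −78 °C give the racemic silyl enol ether F1. Ozonolysis as in step 7 gives the racemic aldehyde acid F2, and esterification as in step 8 gives the racemic aldehyde methyl ester F3. F3 is separated by preparative chromatography on a chiral stationary phase (amylose tris(3,5-dimethylphenylcarbamate), supercritical CO2/i-PrOH). The (1R,2R) enantiomer is 16, where the route is rejoined.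

Step 16 (Still–Gennari olefination: the arylacetaldehyde 28 can enolise, the product can drift into conjugation with the arene, and the Z:E ratio may be lower than hoped). Fallback by a Z-selective Wittig reaction of an α-silyloxy ketone: setting out from 28, NaBH4 in MeOH gives 2-[2,5-bis(tert-butyldimethylsilyloxy)-3-methylphenyl]ethanol F4. I2, PPh3 and imidazole give the primary iodide F5, and PPh3 in MeCN at reflux gives the phosphonium iodide F6. KN(SiMe3)2 in THF at −78 °C forms the ylide F7, which reacts with commercial 1-(tert-butyldimethylsilyloxy)propan-2-one to give the (Z)-allyl silyl ether F8; unstabilised ylides give Z-trisubstituted allylic ethers with α-alkoxy ketones. Pyridinium p-toluenesulfonate in MeOH cleaves only the primary alkyl silyl ether and gives 32, where the route is rejoined.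

Step 20 (acylation of the hindered secondary sulfonyl carbanion by the neopentyl-type lactone: slow addition, two equivalents of fragment B needed, possible drift of the double bond in the β-keto sulfone). Fallback by α-selective allylbarium addition at the aldehyde oxidation level, with no sulfone: setting out from 22, i-Bu2AlH (1.1 equiv, CH2Cl2, −78 °C) gives the lactol F9. In parallel, 32 with PPh3 and N-chlorosuccinimide gives the (Z)-allylic chloride F10. Reactive barium (from BaI2 and two equivalents of Li(C12H10), lithium biphenylide, THF) converts F10 at −78 °C into the allylbarium chloride F11, which adds at its α-carbon and with retention of the Z geometry to the open hydroxy aldehyde form of F9 (3 equiv) to give the diol F12. Dess–Martin periodinane with pyridine oxidises both secondary alcohols and gives 38, where the route is rejoined; 34 to 37 are bypassed.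

## Further compounds

F1 | step 6 | racemic cis-1,5-dimethyl-3-(trimethylsilyloxy)bicyclo[3.3.0]oct-2-ene (both enantiomers) | C[Si](C)(C)OC1=C[C@]2(C)CCC[C@]2(C)C1.C[Si](C)(C)OC1=C[C@@]2(C)CCC[C@@]2(C)C1
F2 | step 6 | racemic cis-2-(2-formyl-1,2-dimethylcyclopentyl)acetic acid (both enantiomers) | OC(=O)C[C@@]1(C)CCC[C@@]1(C)C=O.OC(=O)C[C@]1(C)CCC[C@]1(C)C=O
F3 | step 6 | racemic methyl cis-2-(2-formyl-1,2-dimethylcyclopentyl)acetate (both enantiomers) | COC(=O)C[C@@]1(C)CCC[C@@]1(C)C=O.COC(=O)C[C@]1(C)CCC[C@]1(C)C=O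
F4 | step 16 | 2-[2,5-bis(tert-butyldimethylsilyloxy)-3-methylphenyl]ethanol | OCCc1cc(O[Si](C)(C)C(C)(C)C)cc(C)c1O[Si](C)(C)C(C)(C)C
F5 | step 16 | 2,5-bis(tert-butyldimethylsilyloxy)-1-(2-iodoethyl)-3-methylbenzene | ICCc1cc(O[Si](C)(C)C(C)(C)C)cc(C)c1O[Si](C)(C)C(C)(C)C
F6 | step 16 | {2-[2,5-bis(tert-butyldimethylsilyloxy)-3-methylphenyl]ethyl}triphenylphosphonium iodide | [I-].c1ccccc1[P+](CCc1cc(O[Si](C)(C)C(C)(C)C)cc(C)c1O[Si](C)(C)C(C)(C)C)(c1ccccc1)c1ccccc1
F7 | step 16 | {2-[2,5-bis(tert-butyldimethylsilyloxy)-3-methylphenyl]ethylidene}triphenylphosphorane | c1ccccc1P(=CCc1cc(O[Si](C)(C)C(C)(C)C)cc(C)c1O[Si](C)(C)C(C)(C)C)(c1ccccc1)c1ccccc1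
F8 | step 16 | 2,5-bis(tert-butyldimethylsilyloxy)-1-[(Z)-4-(tert-butyldimethylsilyloxy)-3-methylbut-2-en-1-yl]-3-methylbenzene | C/C(=C/Cc1cc(O[Si](C)(C)C(C)(C)C)cc(C)c1O[Si](C)(C)C(C)(C)C)CO[Si](C)(C)C(C)(C)C
F9 | step 20 | (4aR,7aR)-4a,7a-dimethyl-1-[(E)-3-methyl-3-(triethylsilyloxy)but-1-en-1-yl]octahydrocyclopenta[c]pyran-3-ol (lactol, epimer mixture) | OC1C[C@@]2(C)CCC[C@@]2(C)C(/C=C/C(C)(C)O[Si](CC)(CC)CC)O1
F10 | step 20 | 2,5-bis(tert-butyldimethylsilyloxy)-1-[(Z)-4-chloro-3-methylbut-2-en-1-yl]-3-methylbenzene | C/C(=C/Cc1cc(O[Si](C)(C)C(C)(C)C)cc(C)c1O[Si](C)(C)C(C)(C)C)CCl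
F11 | step 20 | {(Z)-4-[2,5-bis(tert-butyldimethylsilyloxy)-3-methylphenyl]-2-methylbut-2-en-1-yl}barium chloride | C/C(=C/Cc1cc(O[Si](C)(C)C(C)(C)C)cc(C)c1O[Si](C)(C)C(C)(C)C)C[Ba]Cl
F12 | step 20 | (4Z)-6-[2,5-bis(tert-butyldimethylsilyloxy)-3-methylphenyl]-1-[(1R,2R)-2-[(E)-1-hydroxy-4-methyl-4-(triethylsilyloxy)pent-2-en-1-yl]-1,2-dimethylcyclopentyl]-4-methylhex-4-en-2-ol (diastereomer mixture) | C/C(=C/Cc1cc(O[Si](C)(C)C(C)(C)C)cc(C)c1O[Si](C)(C)C(C)(C)C)CC(O)C[C@@]1(C)CCC[C@@]1(C)C(O)/C=C/C(C)(C)O[Si](CC)(CC)CC
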